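## Retrosynthetic overview

1. Target ⇒ acetonide removal and O-acylation of the C6 hydroxyl of the bicyclic core with (R)-2-methylglyceric acid acetonide, itself made from (S)-lactic acid through its pivalaldehyde dioxolanone.
2. Ten-membered ring (second ring formed) ⇒ C6–C7 bond by a cathodic, chromium-catalysed intramolecular allylation of a 3-(bromomethyl)butenolide onto a C6 enal; C6 and C7 are set here under control of C8.
3. Butenolide (first ring formed) ⇒ 2-(bromomethyl)acrylate of the C8 allylic alcohol, ring-closing metathesis (C7=C11).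
4. Acyclic chain ⇒ C3–C4 B-alkyl Suzuki coupling of an (E)-diene chlorohydrin (from (S)-epichlorohydrin, acetylene, Me3Al and vinyl bromide; carries C8) with a (Z)-iodoalkene from mono-silylated butynediol; C7 vinyl from the epoxide and a sulfonium ylide.

Assumption: atom labels follow germacrane numbering (C8 lactone carbinol, C7 ring fusion, C6 acyloxy carbon, C15 acetoxymethyl carbon); the target is 6R,7R,8S,2'R with a 1(10)E olefin and a 4,5-olefin in which C3 and C6 are cis.

## Route

Step 1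
Reactants: 1 (S)-epichlorohydrin
Product: 2 (2S)-1-chloropent-4-yn-2-ol
Conditions: HC≡CH, n-BuLi, THF, −78 °C; BF3·OEt2; then 1, −78 °C; NH4Cl (aq)
Reagents that add atoms: acetylene (used as lithium acetylide), C#C
Why: BF3-promoted SN2 opening of the epoxide at its CH2 terminus by lithium acetylide (Yamaguchi-type alkynylation) does not touch the C–O bond of the stereocentre, so C8 is bought with 1.

Step 2
Reactants: 2 (2S)-1-chloropent-4-yn-2-ol
Product: 4 (2S,4E)-1-chloro-4-methylhepta-4,6-dien-2-ol, via alkenylalane 3 (not isolated)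
Conditions: Me3Al (3 equiv), Cp2ZrCl2 (25 mol %), CH2Cl2, 0 °C → rt; then CH2=CHBr, ZnCl2, Pd(PPh3)4 (5 mol %), THF, rt
Reagents that add atoms: trimethylaluminium, C[Al](C)C; vinyl bromide, C=CBr
Why: Zirconium-catalysed Negishi carboalumination adds CH3 and Al syn across the terminal alkyne (CH3 to the internal carbon) and the alkenylalane is coupled in the same flask with vinyl bromide under zerovalent palladium/ZnCl2 catalysis with retention, which fixes the 1(10)E olefin.

Step 3
Reactants: 5 4-[(tert-butyldimethylsilyl)oxy]but-2-yn-1-ol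
Product: 7 (2Z)-4-[(tert-butyldimethylsilyl)oxy]-2-iodobut-2-en-1-ol, via vinylstannane 6 (not isolated)
Conditions: Bu3SnH, [Cp*RuCl]4 (1.5 mol %), CH2Cl2, rt; then I2, CH2Cl2, 0 °C
Reagents that add atoms: iodine, [I][I]
Why: Hydroxyl-directed ruthenium-catalysed trans-hydrostannation puts tin on the alkyne carbon next to the free CH2OH with H anti to it, and iododestannylation goes with retention, so the iodide (later replaced by C3) is cis to the silyloxymethyl carbon C6.

Step 4
Reactants: 4 (2S,4E)-1-chloro-4-methylhepta-4,6-dien-2-ol; 7 (2Z)-4-[(tert-butyldimethylsilyl)oxy]-2-iodobut-2-en-1-ol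
Product: 10 (2E,5E)-2-{2-[(tert-butyldimethylsilyl)oxy]ethylidene}-6-methyl-7-[(2S)-oxiran-2-yl]hept-5-en-1-ol, via alkylborane 8 (not isolated), via chlorohydrin 9 (not isolated)
Conditions: 4, 9-BBN-H (2.2 equiv), THF, 0 °C → rt; then 7, PdCl2(dppf) (5 mol %), AsPh3, Cs2CO3, DMF/H2O, rt; then NaOH (1 M aq), rt
Reagents that add atoms: none
Why: 9-BBN hydroborates only the terminal CH2 of the diene, the B-alkyl Suzuki–Miyaura coupling joins C3 to C4 with retention of the iodoalkene geometry (C3 cis to C6), and hydroxide then closes the chlorohydrin to the epoxide by O-attack on CH2Cl, leaving C8 untouched.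

Step 5
Reactants: 10 (2E,5E)-2-{2-[(tert-butyldimethylsilyl)oxy]ethylidene}-6-methyl-7-[(2S)-oxiran-2-yl]hept-5-en-1-ol
Product: 11 (2E,5E,8S)-2-{2-[(tert-butyldimethylsilyl)oxy]ethylidene}-6-methyldeca-5,9-diene-1,8-diol
Conditions: Me3S+ I− (4 equiv), n-BuLi (3.8 equiv), THF, −10 °C → rt
Reagents that add atoms: trimethylsulfonium iodide, C[S+](C)C.[I-]
Why: Dimethylsulfonium methylide opens the terminal epoxide at C7 and the β-alkoxy sulfonium salt loses Me2S on deprotonation (epoxide to allylic alcohol homologation), so the C8–O bond and its configuration are kept.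

Step 6
Reactants: 11 (2E,5E,8S)-2-{2-[(tert-butyldimethylsilyl)oxy]ethylidene}-6-methyldeca-5,9-diene-1,8-diol
Product: 12 (2E,5E,8S)-2-{2-[(tert-butyldimethylsilyl)oxy]ethylidene}-8-hydroxy-6-methyldeca-5,9-dien-1-yl acetate
Conditions: AcCl (1.05 equiv), 2,4,6-collidine, CH2Cl2, −78 °C
Reagents that add atoms: acetyl chloride, CC(=O)Cl
Why: Kinetic acylation at −78 °C takes the primary allylic C15 hydroxyl and leaves the secondary C8 hydroxyl.

Step 7
Reactants: 12 (2E,5E,8S)-2-{2-[(tert-butyldimethylsilyl)oxy]ethylidene}-8-hydroxy-6-methyldeca-5,9-dien-1-yl acetate; 13 2-(bromomethyl)prop-2-enoic acid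
Product: 14 (3S,5E,9E)-9-(acetoxymethyl)-11-[(tert-butyldimethylsilyl)oxy]-5-methylundeca-1,5,9-trien-3-yl 2-(bromomethyl)prop-2-enoate
Conditions: DCC, DMAP (10 mol %), CH2Cl2, −20 → 0 °C
Reagents that add atoms: none
Why: Steglich esterification acylates the C8 hydroxyl on oxygen (no inversion), and catalytic DMAP at low temperature limits attack on the allylic bromide.

Step 8
Reactants: 14 (3S,5E,9E)-9-(acetoxymethyl)-11-[(tert-butyldimethylsilyl)oxy]-5-methylundeca-1,5,9-trien-3-yl 2-(bromomethyl)prop-2-enoate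
Product: 15 (5S)-5-[(2E,6E)-6-(acetoxymethyl)-8-[(tert-butyldimethylsilyl)oxy]-2-methylocta-2,6-dien-1-yl]-3-(bromomethyl)furan-2(5H)-one
Conditions: second-generation Grubbs catalyst RuCl2(=CHPh)(PCy3)(H2IMes) (5 mol %), toluene (5 mM), 80 °C
Reagents that add atoms: none
Why: Ring-closing metathesis between the C7 vinyl group and the acrylate methylene closes the five-membered butenolide and expels ethylene, while the trisubstituted olefins are too hindered to take part.

Step 9
Reactants: 15 (5S)-5-[(2E,6E)-6-(acetoxymethyl)-8-[(tert-butyldimethylsilyl)oxy]-2-methylocta-2,6-dien-1-yl]-3-(bromomethyl)furan-2(5H)-one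
Product: 16 (5S)-5-[(2E,6E)-6-(acetoxymethyl)-8-hydroxy-2-methylocta-2,6-dien-1-yl]-3-(bromomethyl)furan-2(5H)-one
Conditions: HF (48 % aq), MeCN, 0 °C
Reagents that add atoms: none
Why: Acidic fluoride cleaves the primary silyl ether without a nucleophilic base, so the allylic bromide, butenolide and acetate survive.

Step 10
Reactants: 16 (5S)-5-[(2E,6E)-6-(acetoxymethyl)-8-hydroxy-2-methylocta-2,6-dien-1-yl]-3-(bromomethyl)furan-2(5H)-one
Product: 17 (5S)-5-[(2E,6E)-6-(acetoxymethyl)-2-methyl-8-oxoocta-2,6-dien-1-yl]-3-(bromomethyl)furan-2(5H)-one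
Conditions: Dess–Martin periodinane, NaHCO3, CH2Cl2, 0 °C → rt
Reagents that add atoms: none
Why: Buffered Dess–Martin oxidation gives the enal under neutral conditions that do not isomerise the C4=C5 bond (C3 stays cis to C6).

Step 11
Reactants: 17 (5S)-5-[(2E,6E)-6-(acetoxymethyl)-2-methyl-8-oxoocta-2,6-dien-1-yl]-3-(bromomethyl)furan-2(5H)-one
Product: 20 [(3aS,4R,5E,9E,11aS)-4-hydroxy-10-methyl-3-methylidene-2-oxo-2,3,3a,4,7,8,11,11a-octahydrocyclodeca[b]furan-6-yl]methyl acetate, via allylchromium 18 (not isolated), via silyl ether 19 (not isolated)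
Conditions: CrCl2 (15 mol %), Me3SiCl (3 equiv), LiCl, DMF/THF (1:3), undivided cell, Al anode, Ni-foam cathode, constant current (2.3 F/mol), 17 added over 10 h (3 mM final), 25 °C; then citric acid (10 % aq), THF, 0 °C
Reagents that add atoms: none
Why: Proposed new method: chromium-electrocatalytic Nozaki–Hiyama–Kishi macrocyclisation of a 3-(bromomethyl)butenolide, in which the cathode reduces trivalent chromium to divalent chromium, two equivalents of which turn the C13–Br bond into a σ-allylchromium species that adds through C7 to the tethered C6 aldehyde in a six-membered Zimmerman–Traxler chair, Me3SiCl silylates the chromium alkoxide so that the metal is released for re-reduction and O6 cannot translactonise onto C12, and because the allylmetal forms only as fast as charge is passed its standing concentration stays low enough for ring closure to outrun oligomerisation; the allyl unit is locked in the lactone with C8 trans to C13, so the chair with C5 equatorial should give the anti C6-OH/C7–C8 relationship (6R), and bond formation on the butenolide face opposite C9 should give the trans-fused lactone (the C7 configuration that reads 7R in the target), both centres being set by C8; the closest known reactions are the intermolecular electrochemical chromium-catalysed Nozaki–Hiyama–Kishi allylation, zinc Barbier reactions of 3-(bromomethyl)furan-2(5H)-ones with aldehydes and stoichiometric CrCl2 macrocyclisations of allylic halides onto aldehydes.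

Step 12
Reactants: 21 (S)-lactic acid
Product: 22 (2S,5S)-2-tert-butyl-5-methyl-1,3-dioxolan-4-one
Conditions: t-BuCHO, TsOH (cat.), H2SO4 (cat.), pentane, reflux (Dean–Stark); crystallisation at −78 °C
Reagents that add atoms: pivalaldehyde, CC(C)(C)C=O
Why: Acid-catalysed acetalisation (Seebach dioxolanone) under thermodynamic control favours the cis acetal, purified by crystallisation; the lactic acid centre is not touched and controls the acetal carbon.

Step 13
Reactants: 22 (2S,5S)-2-tert-butyl-5-methyl-1,3-dioxolan-4-one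
Product: 24 (2S,5R)-2-tert-butyl-5-(hydroxymethyl)-5-methyl-1,3-dioxolan-4-one, via lithium enolate 23 (not isolated)
Conditions: LiN(iPr)2, THF, −78 °C; CH2O (g, from cracked paraformaldehyde), −78 °C; AcOH
Reagents that add atoms: formaldehyde, C=O
Why: Self-regeneration of stereocentres: the enolate is planar at C5, the tert-butyl acetal shields one face and formaldehyde adds anti to it (aldol addition), giving the quaternary centre with net retention.

Step 14
Reactants: 24 (2S,5R)-2-tert-butyl-5-(hydroxymethyl)-5-methyl-1,3-dioxolan-4-one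
Product: 25 (2R)-2,3-dihydroxy-2-methylpropanoic acid
Conditions: LiOH, THF/H2O, 0 °C → rt; then HCl (aq) to pH 2
Reagents that add atoms: water, O
Why: Saponification opens the dioxolanone and the hemiacetal loses pivalaldehyde; no bond to the quaternary centre is broken.

Step 15
Reactants: 25 (2R)-2,3-dihydroxy-2-methylpropanoic acid
Product: 26 (4R)-2,2,4-trimethyl-1,3-dioxolane-4-carboxylic acid
Conditions: Me2C(OMe)2, acetone, TsOH (cat.), rt
Reagents that add atoms: 2,2-dimethoxypropane, COC(C)(C)OC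
Why: Acid-catalysed ketalisation ties the 1,2-diol into the thermodynamically preferred 1,3-dioxolane and leaves the carboxylic acid free.

Step 16
Reactants: 20 [(3aS,4R,5E,9E,11aS)-4-hydroxy-10-methyl-3-methylidene-2-oxo-2,3,3a,4,7,8,11,11a-octahydrocyclodeca[b]furan-6-yl]methyl acetate; 26 (4R)-2,2,4-trimethyl-1,3-dioxolane-4-carboxylic acid
Product: 28 [(3aR,4R,5E,9E,11aS)-6-(acetoxymethyl)-10-methyl-3-methylidene-2-oxo-2,3,3a,4,7,8,11,11a-octahydrocyclodeca[b]furan-4-yl] (4R)-2,2,4-trimethyl-1,3-dioxolane-4-carboxylate, via mixed anhydride 27 (not isolated)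
Conditions: 26, 2,4,6-trichlorobenzoyl chloride, Et3N, toluene, rt; then 20, DMAP, rt
Reagents that add atoms: none
Why: Yamaguchi esterification through the mixed anhydride acylates the hindered C6 hydroxyl on oxygen without touching C6 or the quaternary centre.

Step 17
Reactants: 28 [(3aR,4R,5E,9E,11aS)-6-(acetoxymethyl)-10-methyl-3-methylidene-2-oxo-2,3,3a,4,7,8,11,11a-octahydrocyclodeca[b]furan-4-yl] (4R)-2,2,4-trimethyl-1,3-dioxolane-4-carboxylate
Product: 29 [(3aR,4R,5E,9E,11aS)-6-(acetoxymethyl)-10-methyl-3-methylidene-2-oxo-2,3,3a,4,7,8,11,11a-octahydrocyclodeca[b]furan-4-yl] (2R)-2,3-dihydroxy-2-methylpropanoate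
Conditions: AcOH/H2O (4:1), 40 °C
Reagents that add atoms: none
Why: Mild aqueous acid hydrolyses the terminal acetonide faster than it affects the allylic esters or the diene, releasing the diol.

## Compound list

1 | (S)-epichlorohydrin | ClC[C@@H]1CO1 | starting material
2 | (2S)-1-chloropent-4-yn-2-ol | ClC[C@@H](O)CC#C | intermediate
3 | (E)-alkenyl(dimethyl)alane of 2, hydroxyl as its dimethylaluminium alkoxide (formed in the flask) | ClC[C@@H](O[Al](C)C)C/C(C)=C/[Al](C)C | intermediate
4 | (2S,4E)-1-chloro-4-methylhepta-4,6-dien-2-ol | ClC[C@@H](O)C/C(C)=C/C=C | intermediate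
5 | 4-[(tert-butyldimethylsilyl)oxy]but-2-yn-1-ol | OCC#CCO[Si](C)(C)C(C)(C)C | starting material
6 | (2Z)-4-[(tert-butyldimethylsilyl)oxy]-2-(tributylstannyl)but-2-en-1-ol (formed in the flask) | OC/C(=C/CO[Si](C)(C)C(C)(C)C)[Sn](CCCC)(CCCC)CCCC | intermediate
7 | (2Z)-4-[(tert-butyldimethylsilyl)oxy]-2-iodobut-2-en-1-ol | OC/C(I)=C/CO[Si](C)(C)C(C)(C)C | intermediate
8 | 9-[(3E,6S)-7-chloro-6-hydroxy-4-methylhept-3-en-1-yl]-9-borabicyclo[3.3.1]nonane (formed in the flask) | ClC[C@@H](O)C/C(C)=C/CCB1C2CCCC1CCC2 | intermediate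
9 | (2E,5E,8S)-2-{2-[(tert-butyldimethylsilyl)oxy]ethylidene}-9-chloro-6-methylnon-5-ene-1,8-diol (formed in the flask) | ClC[C@@H](O)C/C(C)=C/CC/C(CO)=C\CO[Si](C)(C)C(C)(C)C | intermediate
10 | (2E,5E)-2-{2-[(tert-butyldimethylsilyl)oxy]ethylidene}-6-methyl-7-[(2S)-oxiran-2-yl]hept-5-en-1-ol | C1O[C@H]1C/C(C)=C/CC/C(CO)=C\CO[Si](C)(C)C(C)(C)C | intermediate
11 | (2E,5E,8S)-2-{2-[(tert-butyldimethylsilyl)oxy]ethylidene}-6-methyldeca-5,9-diene-1,8-diol | C=C[C@@H](O)C/C(C)=C/CC/C(CO)=C\CO[Si](C)(C)C(C)(C)C | intermediate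
12 | (2E,5E,8S)-2-{2-[(tert-butyldimethylsilyl)oxy]ethylidene}-8-hydroxy-6-methyldeca-5,9-dien-1-yl acetate | C=C[C@@H](O)C/C(C)=C/CC/C(COC(C)=O)=C\CO[Si](C)(C)C(C)(C)C | intermediate
13 | 2-(bromomethyl)prop-2-enoic acid | C=C(CBr)C(=O)O | starting material
14 | (3S,5E,9E)-9-(acetoxymethyl)-11-[(tert-butyldimethylsilyl)oxy]-5-methylundeca-1,5,9-trien-3-yl 2-(bromomethyl)prop-2-enoate | C=C[C@@H](OC(=O)C(=C)CBr)C/C(C)=C/CC/C(COC(C)=O)=C\CO[Si](C)(C)C(C)(C)C | intermediate
15 | (5S)-5-[(2E,6E)-6-(acetoxymethyl)-8-[(tert-butyldimethylsilyl)oxy]-2-methylocta-2,6-dien-1-yl]-3-(bromomethyl)furan-2(5H)-one | BrCC1=C[C@@H](OC1=O)C/C(C)=C/CC/C(COC(C)=O)=C\CO[Si](C)(C)C(C)(C)C | intermediate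
16 | (5S)-5-[(2E,6E)-6-(acetoxymethyl)-8-hydroxy-2-methylocta-2,6-dien-1-yl]-3-(bromomethyl)furan-2(5H)-one | BrCC1=C[C@@H](OC1=O)C/C(C)=C/CC/C(COC(C)=O)=C\CO | intermediate
17 | (5S)-5-[(2E,6E)-6-(acetoxymethyl)-2-methyl-8-oxoocta-2,6-dien-1-yl]-3-(bromomethyl)furan-2(5H)-one (C3 cis to the aldehyde carbon C6) | BrCC1=C[C@@H](OC1=O)C/C(C)=C/CC/C(COC(C)=O)=C\C=O | intermediate
18 | {[(5S)-5-[(2E,6E)-6-(acetoxymethyl)-2-methyl-8-oxoocta-2,6-dien-1-yl]-2-oxo-2,5-dihydrofuran-3-yl]methyl}chromium dichloride, solvated (formed in the flask) | Cl[Cr](Cl)CC1=C[C@@H](OC1=O)C/C(C)=C/CC/C(COC(C)=O)=C\C=O | intermediate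
19 | [(3aR,4R,5E,9E,11aS)-10-methyl-3-methylidene-2-oxo-4-[(trimethylsilyl)oxy]-2,3,3a,4,7,8,11,11a-octahydrocyclodeca[b]furan-6-yl]methyl acetate (formed in the flask) | C=C1C(=O)O[C@H]2C/C(C)=C/CC/C(COC(C)=O)=C\[C@@H](O[Si](C)(C)C)[C@H]12 | intermediate
20 | [(3aS,4R,5E,9E,11aS)-4-hydroxy-10-methyl-3-methylidene-2-oxo-2,3,3a,4,7,8,11,11a-octahydrocyclodeca[b]furan-6-yl]methyl acetate (same spatial arrangement as the target; 3a reads S only because the free hydroxyl changes the ranking) | C=C1C(=O)O[C@H]2C/C(C)=C/CC/C(COC(C)=O)=C\[C@@H](O)[C@H]12 | intermediate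
21 | (S)-lactic acid | C[C@H](O)C(=O)O | starting material
22 | (2S,5S)-2-tert-butyl-5-methyl-1,3-dioxolan-4-one | C[C@@H]1O[C@H](C(C)(C)C)OC1=O | intermediate
23 | lithium enolate of 22, (2S)-2-tert-butyl-5-methyl-1,3-dioxol-4-olate (formed in the flask) | CC1=C(O[Li])O[C@H](O1)C(C)(C)C | intermediate
24 | (2S,5R)-2-tert-butyl-5-(hydroxymethyl)-5-methyl-1,3-dioxolan-4-one | C[C@]1(CO)O[C@H](C(C)(C)C)OC1=O | intermediate
25 | (2R)-2,3-dihydroxy-2-methylpropanoic acid | OC(=O)[C@](C)(O)CO | intermediate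
26 | (4R)-2,2,4-trimethyl-1,3-dioxolane-4-carboxylic acid | OC(=O)[C@@]1(C)COC(C)(C)O1 | intermediate
27 | (4R)-2,2,4-trimethyl-1,3-dioxolane-4-carboxylic 2,4,6-trichlorobenzoic anhydride (formed in the flask) | O=C(OC(=O)[C@@]1(C)COC(C)(C)O1)c1c(Cl)cc(Cl)cc1Cl | intermediate
28 | [(3aR,4R,5E,9E,11aS)-6-(acetoxymethyl)-10-methyl-3-methylidene-2-oxo-2,3,3a,4,7,8,11,11a-octahydrocyclodeca[b]furan-4-yl] (4R)-2,2,4-trimethyl-1,3-dioxolane-4-carboxylate | C=C1C(=O)O[C@H]2C/C(C)=C/CC/C(COC(C)=O)=C\[C@@H](OC(=O)[C@@]3(C)COC(C)(C)O3)[C@H]12 | intermediate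
29 | [(3aR,4R,5E,9E,11aS)-6-(acetoxymethyl)-10-methyl-3-methylidene-2-oxo-2,3,3a,4,7,8,11,11a-octahydrocyclodeca[b]furan-4-yl] (2R)-2,3-dihydroxy-2-methylpropanoate | C=C1C(=O)O[C@H]2C/C(C)=C/CC/C(COC(C)=O)=C\[C@@H](OC(=O)[C@](C)(O)CO)[C@H]12 | target

## Count and risks

Total step count: 17. Longest linear sequence: 12 steps from 1 (steps 1, 2, 4–11, 16, 17).

**Step 11 (proposed new step).** The main risks are the wrong diastereomer (C6 epimer or cis-fused lactone), oligomers, and attack through C13 giving a twelve-membered ring. The fallback uses known chemistry, sets out from 17 and comes back to the route at 28. It drops electrolysis and chromium and closes the ring with stoichiometric zinc dust in THF/aqueous NH4Cl under syringe-pump dilution, the established mode of reaction of 3-(bromomethyl)furan-2(5H)-ones with aldehydes, and accepts whatever C6 configuration results. The anti product is 20 and goes on through step 16. The syn product, [(3aS,4S,5E,9E,11aS)-4-hydroxy-10-methyl-3-methylidene-2-oxo-2,3,3a,4,7,8,11,11a-octahydrocyclodeca[b]furan-6-yl]methyl acetate F1, is esterified with acid 26 under Mitsunobu conditions (PPh3, DIAD, toluene, 0 °C). This inverts C6, so both diastereomers converge on 28.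

**Step 8.** The allylic bromide and the 1,1-disubstituted acrylate may make the metathesis sluggish or decompose the ruthenium carbene. The fallback sets out from 12 and comes back at 15, bringing in the bromide only after ring closure. Compound 12 is acylated with acryloyl chloride/iPr2NEt to (3S,5E,9E)-9-(acetoxymethyl)-11-[(tert-butyldimethylsilyl)oxy]-5-methylundeca-1,5,9-trien-3-yl prop-2-enoate F2. This is closed with the second-generation Grubbs catalyst at 40 °C to the unsubstituted butenolide (5S)-5-[(2E,6E)-6-(acetoxymethyl)-8-[(tert-butyldimethylsilyl)oxy]-2-methylocta-2,6-dien-1-yl]furan-2(5H)-one F3. A Morita–Baylis–Hillman reaction with aqueous formaldehyde (imidazole, THF/H2O) gives (5S)-5-[(2E,6E)-6-(acetoxymethyl)-8-[(tert-butyldimethylsilyl)oxy]-2-methylocta-2,6-dien-1-yl]-3-(hydroxymethyl)furan-2(5H)-one F4, and Appel bromination (CBr4, PPh3) gives 15.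

**Step 17.** Aqueous acid may cause transannular cyclisation of the diene or ionise the allylic esters before the acetonide is gone. The fallback sets out from 25 (and uses 20) and comes back at 29, replacing the acid-labile acetonide by fluoride-labile silyl ethers. Compound 25 is per-silylated (Et3SiOTf, 2,6-lutidine) to triethylsilyl (2R)-2-methyl-2,3-bis[(triethylsilyl)oxy]propanoate F5. The silyl ester is cleaved (K2CO3, MeOH, 0 °C) to (2R)-2-methyl-2,3-bis[(triethylsilyl)oxy]propanoic acid F6. Yamaguchi coupling with 20 gives [(3aR,4R,5E,9E,11aS)-6-(acetoxymethyl)-10-methyl-3-methylidene-2-oxo-2,3,3a,4,7,8,11,11a-octahydrocyclodeca[b]furan-4-yl] (2R)-2-methyl-2,3-bis[(triethylsilyl)oxy]propanoate F7, and HF·pyridine in THF/pyridine at 0 °C removes both silyl ethers to give 29.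

## Further compounds

F1 | step 11 | [(3aS,4S,5E,9E,11aS)-4-hydroxy-10-methyl-3-methylidene-2-oxo-2,3,3a,4,7,8,11,11a-octahydrocyclodeca[b]furan-6-yl]methyl acetate (C6 epimer of 20) | C=C1C(=O)O[C@H]2C/C(C)=C/CC/C(COC(C)=O)=C\[C@H](O)[C@H]12
F2 | step 8 | (3S,5E,9E)-9-(acetoxymethyl)-11-[(tert-butyldimethylsilyl)oxy]-5-methylundeca-1,5,9-trien-3-yl prop-2-enoate | C=C[C@@H](OC(=O)C=C)C/C(C)=C/CC/C(COC(C)=O)=C\CO[Si](C)(C)C(C)(C)C
F3 | step 8 | (5S)-5-[(2E,6E)-6-(acetoxymethyl)-8-[(tert-butyldimethylsilyl)oxy]-2-methylocta-2,6-dien-1-yl]furan-2(5H)-one | O=C1C=C[C@@H](O1)C/C(C)=C/CC/C(COC(C)=O)=C\CO[Si](C)(C)C(C)(C)C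
F4 | step 8 | (5S)-5-[(2E,6E)-6-(acetoxymethyl)-8-[(tert-butyldimethylsilyl)oxy]-2-methylocta-2,6-dien-1-yl]-3-(hydroxymethyl)furan-2(5H)-one | OCC1=C[C@@H](OC1=O)C/C(C)=C/CC/C(COC(C)=O)=C\CO[Si](C)(C)C(C)(C)C
F5 | step 17 | triethylsilyl (2R)-2-methyl-2,3-bis[(triethylsilyl)oxy]propanoate | CC[Si](CC)(CC)OC(=O)[C@](C)(O[Si](CC)(CC)CC)CO[Si](CC)(CC)CC
F6 | step 17 | (2R)-2-methyl-2,3-bis[(triethylsilyl)oxy]propanoic acid | OC(=O)[C@](C)(O[Si](CC)(CC)CC)CO[Si](CC)(CC)CC
F7 | step 17 | [(3aR,4R,5E,9E,11aS)-6-(acetoxymethyl)-10-methyl-3-methylidene-2-oxo-2,3,3a,4,7,8,11,11a-octahydrocyclodeca[b]furan-4-yl] (2R)-2-methyl-2,3-bis[(triethylsilyl)oxy]propanoate | C=C1C(=O)O[C@H]2C/C(C)=C/CC/C(COC(C)=O)=C\[C@@H](OC(=O)[C@](C)(O[Si](CC)(CC)CC)CO[Si](CC)(CC)CC)[C@H]12
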